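Count turnovers first, beginning with the dusk run, where the balance at the last reading stands further from closing than in the winter run.

all flasks: G 16 mM

| charge | L | remark | time |
|---|---|---|---|
| dusk | 20 mM | run made earlier |  |
| winter | 34 mM | run made earlier |  |
| blue | 14.0 mM |  | 6.0 h |
| green | 22.0 mM |  | 6.0 h |
- dusk (time / h: G / %, D / %): 0.250: 47, 44; 0.833: 33, 53; 1.33: 22, 50; 2.00: 14, 49; 3.00: 15, 50
- winter (time / h: G / %, D / %): 0.250: 27, 67; 0.417: 15, 71; 0.833: 10, 80; 1.50: 4, 86; 3.00: 1, 85

(standard deviation of a reading: 2 percentage points)
- part of the G that has reacted at the end, blue
- part of the G that has reacted at the end, green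
- what raising the concentration of L from its lowest to its highest value here does to the part of the G that has reacted (changes below 5 percentage points count as none) (no change / it rises / it falls)
- the numbers in the tables scatter with a standard deviation of 2 percentage points
- what has gone from G into another species counts as reacted, even if it can come back

At 3.00 h the dusk run reads G 15% and D 50%, so 35.0% of the G is unseen. I suppose that the unseen species is G joined to D, holding 2 G. Then the dusk run has made D from 67.5% of its G, or 10.8 mM, out of 20 mM of L, which is about 1.85 L per turnover. So I divide L charged by 2 and by G charged. In blue this gives 0.438, my turnover count, and below 1 it marks L as the limiting reagent. In green it gives 0.688. On that supposition each D can take up one more G, so I reckon 87.6% reacted in blue. In green the doubled count is 1.38, and the count is larger than in blue, so I reckon that the part reacted rises with L.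

The forecast, holding that “D yield scales roughly with L”, gives 80% for blue, lower than my 87.6%, 87% for green, and for the trend: it rises.

The simulation gives 81.8% for blue and 95.1% for green, so it rises, by 13 percentage points.

    G + L → Q + D (k = 4.51 M⁻¹ min⁻¹)
    L + Q ⇌ X, settled at all times (K = 80800 M⁻¹)
    G + D → E (k = 0.480 M⁻¹ min⁻¹)
    G + Q ⇌ Z, settled at all times (K = 64.1 M⁻¹)
    G ⇌ J (K = 0.282, k = 0.00120 min⁻¹)

In blue at 6.00 h, free L stands at 0.432% of its charge. D plus half of E, which counts double, comes to 0.483 of the G charged, beside the count of 0.438.

In the neighbour flask with 35 mM of L, the count is 1.09, above 1, so G should give out first. It does: 99.9% of the G has reacted, with G at 0.0623% and L at 14.6% of its charge.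

(Readings and results were computed on assumed constants, noise included.)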